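**Retrosynthetic overview**

1. The plan rests on the cis 6,7-dioxygen pair of ring B: C6 (allylic to C5=C10) and C7 (next to the C8 methine) are taken as the two carbonyl carbons of a 1,6-dialdehyde, so C6–C7 is cut and ring B opened; forward, SmI2 pinacol coupling closes ring B and sets both carbinols.
2. The seco dialdehyde comes from a diester via the diol; C6 is placed on C5 by carbonylation of a C5 enol triflate, which fixes the tetrasubstituted C5=C10 alkene by construction.
3. C8 and C9 are cut by an Ireland–Claisen disconnection to the propanoate of a (Z)-2-alkylidene-6,6-dimethylcyclohexanol; a singlet-oxygen ene step later returns oxygen to C5.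
4. The alkylidenecyclohexanol is cut at C9–C10 and C9–C20 into 2,2-dimethylcyclohexanone (ring A), a linalool-derived C9 aldehyde (C9, C11–C16, with C13 set) and a methyl cuprate.
5. Ring order: ring A is bought and carried from the start; ring B is formed in the key step; desilylation and O7 acetylation end the route.

Key step: step 16

Remark: halimane numbering is used throughout (ring A = C1–C5 and C10, ring B = C5–C10, C17 on C8, C18/C19 on C4, C20 on C9, side chain C11–C16); in the oxazaborolidine reduction of step 7 the tetrasubstituted alkylidene arm of the C5 ketone is assumed to act as the large carbonyl substituent, as alkenyl arms of α-substituted enones do.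

Step 1
Reactants: 1 (R)-(−)-linalool
Product: 2 (3R)-3,7-dimethyl-3-(triethylsilyloxy)octa-1,6-diene
Conditions: Et3SiOTf, 2,6-lutidine, CH2Cl2, −78 → 0 °C
Reagents that add atoms: triethylsilyl trifluoromethanesulfonate, CC[Si](CC)(CC)OS(=O)(=O)C(F)(F)F
Why: Silyl ether formation; the silyl triflate with a hindered pyridine base silylates the tertiary allylic alcohol without ionising it, and C13 is not touched.

Step 2
Reactants: 2 (3R)-3,7-dimethyl-3-(triethylsilyloxy)octa-1,6-diene
Product: 3 (4R)-4-methyl-4-(triethylsilyloxy)hex-5-enal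
Conditions: O3 (1 equiv, Sudan Red 7B end point), CH2Cl2–MeOH, −78 °C; Me2S
Reagents that add atoms: ozone, [O-][O+]=O
Why: Ozonolysis with reductive work-up; ozone reacts much faster with the electron-rich trisubstituted alkene than with the monosubstituted vinyl group beside the silyloxy carbon, so one equivalent should cleave only the former and give the C9 aldehyde.

Step 3
Reactants: 4 2,2-dimethylcyclohexanone; 3 (4R)-4-methyl-4-(triethylsilyloxy)hex-5-enal
Product: 6 6-[(4R)-1-hydroxy-4-methyl-4-(triethylsilyloxy)hex-5-en-1-yl]-2,2-dimethylcyclohexan-1-one (mixture at the two new centres), via lithium enolate 5 (not isolated)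
Conditions: LDA, THF, −78 °C; then 3; AcOH quench
Reagents that add atoms: none
Why: Directed aldol addition; 4 can enolise only toward C10 because C4 is quaternary, the kinetic lithium enolate adds to the aldehyde at −78 °C, and the two new stereocentres are erased in steps 4 and 5.

Step 4
Reactants: 6 6-[(4R)-1-hydroxy-4-methyl-4-(triethylsilyloxy)hex-5-en-1-yl]-2,2-dimethylcyclohexan-1-one
Product: 7 2,2-dimethyl-6-[(4R)-4-methyl-4-(triethylsilyloxy)hex-5-enoyl]cyclohexan-1-one (β-diketone, keto form drawn)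
Conditions: Dess–Martin periodinane, CH2Cl2, 23 °C
Reagents that add atoms: none
Why: Dess–Martin oxidation of the β-hydroxy ketone to the β-diketone under neutral conditions that spare the silyl ether and both alkenes.

Step 5
Reactants: 7 2,2-dimethyl-6-[(4R)-4-methyl-4-(triethylsilyloxy)hex-5-enoyl]cyclohexan-1-one
Product: 8 (1E,4R)-1-(3,3-dimethyl-2-oxocyclohexylidene)-4-methyl-4-(triethylsilyloxy)hex-5-en-1-yl trifluoromethanesulfonate (OTf anti to the ring C=O)
Conditions: Tf2O, aq. Me4NOH, toluene, 0 °C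
Reagents that add atoms: trifluoromethanesulfonic anhydride, O=S(=O)(OS(=O)(=O)C(F)(F)F)C(F)(F)F
Why: Enol triflate formation from a β-diketone under non-chelating conditions; the ring oxygen is shielded by the quaternary C4 so the exocyclic oxygen should be sulfonylated, and the ammonium enolate reacts in the W form with the two oxygens anti, which gives the (E)-triflate with the C11 chain syn to the ring carbonyl.

Step 6
Reactants: 8 (1E,4R)-1-(3,3-dimethyl-2-oxocyclohexylidene)-4-methyl-4-(triethylsilyloxy)hex-5-en-1-yl trifluoromethanesulfonate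
Product: 9 (6Z)-2,2-dimethyl-6-[(5R)-5-methyl-5-(triethylsilyloxy)hept-6-en-2-ylidene]cyclohexan-1-one (C11 chain syn to C=O, C20 methyl anti)
Conditions: Me2CuLi (from MeLi and CuI), Et2O–THF, −78 → −40 °C
Reagents that add atoms: lithium dimethylcuprate, [Li+].C[Cu-]C
Why: Organocuprate conjugate addition–elimination on a β-sulfonyloxy enone, which proceeds with retention of alkene geometry, so the new C20 methyl ends anti to the ring carbonyl and the tetrasubstituted C9=C10 alkene is stereodefined.

Step 7
Reactants: 9 (6Z)-2,2-dimethyl-6-[(5R)-5-methyl-5-(triethylsilyloxy)hept-6-en-2-ylidene]cyclohexan-1-one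
Product: 10 (1S,6Z)-2,2-dimethyl-6-[(5R)-5-methyl-5-(triethylsilyloxy)hept-6-en-2-ylidene]cyclohexan-1-ol
Conditions: 1-methyl-3,3-diphenyl-tetrahydro-1H,3H-pyrrolo[1,2-c][1,3,2]oxazaborole [Me-CBS, 0.3 equiv, of the enantiomeric series that gives (1S)-10], catecholborane, toluene, −78 → −40 °C; H2O work-up
Reagents that add atoms: none
Why: Corey–Bakshi–Shibata reduction; with the alkylidene arm as the large group the chosen catalyst enantiomer delivers hydride to the face on which O → C10 → C4 runs clockwise and sets the temporary C5 carbinol as (S), and catecholborane at low temperature should not hydroborate the vinyl group or reduce the hindered enone in the conjugate sense.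

Step 8
Reactants: 10 (1S,6Z)-2,2-dimethyl-6-[(5R)-5-methyl-5-(triethylsilyloxy)hept-6-en-2-ylidene]cyclohexan-1-ol; 11 propanoyl chloride
Product: 12 (1S,6Z)-2,2-dimethyl-6-[(5R)-5-methyl-5-(triethylsilyloxy)hept-6-en-2-ylidene]cyclohexyl propanoate
Conditions: pyridine, DMAP (cat.), CH2Cl2, 0 → 23 °C
Reagents that add atoms: none
Why: DMAP-catalysed acylation of the hindered secondary allylic alcohol; the basic medium avoids allylic ionisation, so C5 keeps its configuration.

Step 9
Reactants: 12 (1S,6Z)-2,2-dimethyl-6-[(5R)-5-methyl-5-(triethylsilyloxy)hept-6-en-2-ylidene]cyclohexyl propanoate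
Product: 16 (2S,3R,6R)-3-(3,3-dimethylcyclohex-1-en-1-yl)-2,3,6-trimethyl-6-(triethylsilyloxy)oct-7-enoic acid, via lithium ester enolate 13 (not isolated), via silyl ketene acetal 14 (not isolated), via silyl ester 15 (not isolated)
Conditions: LDA, THF–HMPA (4:1), −78 °C; t-BuMe2SiCl, −78 → 65 °C; then H2O–THF work-up (silyl ester hydrolysed)
Reagents that add atoms: none
Why: Ireland–Claisen rearrangement; enolisation in THF–HMPA gives the (Z)-silyl ketene acetal, allylic strain with the syn C11 chain holds the C5–O bond pseudo-axial, and a chair transition state on that face transfers the C5 chirality to C9 (R) and, with the C17 methyl pseudo-equatorial and syn to the (E)-placed C20 methyl, to C8 (S), while the alkene moves to C5=C10.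

Step 10
Reactants: 16 (2S,3R,6R)-3-(3,3-dimethylcyclohex-1-en-1-yl)-2,3,6-trimethyl-6-(triethylsilyloxy)oct-7-enoic acid
Product: 17 methyl (2S,3R,6R)-3-(3,3-dimethylcyclohex-1-en-1-yl)-2,3,6-trimethyl-6-(triethylsilyloxy)oct-7-enoate
Conditions: MeI, K2CO3, DMF, 23 °C
Reagents that add atoms: iodomethane, CI
Why: SN2 O-methylation of the carboxylate; the mild carbonate base should not epimerise C8.

Step 11
Reactants: 17 methyl (2S,3R,6R)-3-(3,3-dimethylcyclohex-1-en-1-yl)-2,3,6-trimethyl-6-(triethylsilyloxy)oct-7-enoate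
Product: 19 methyl (2S,3R,6R)-3-(5,5-dimethyl-6-oxocyclohex-1-en-1-yl)-2,3,6-trimethyl-6-(triethylsilyloxy)oct-7-enoate, via allylic hydroperoxide 18 (not isolated)
Conditions: O2, tetraphenylporphyrin (cat.), hν, CH2Cl2, 0 °C; then Ac2O, pyridine, DMAP (cat.), 0 → 23 °C
Reagents that add atoms: oxygen, O=O
Why: Schenck ene reaction followed by Kornblum–DeLaMare-type dehydration; the only allylic hydrogens of the C5=C10 alkene are on C1, so singlet oxygen must bond to C5 and shift the alkene to C10=C1, the vinyl group has no allylic hydrogen and is inert, and acetylation of the hydroperoxide with base-induced loss of acetate gives the C5 ketone.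

Step 12
Reactants: 19 methyl (2S,3R,6R)-3-(5,5-dimethyl-6-oxocyclohex-1-en-1-yl)-2,3,6-trimethyl-6-(triethylsilyloxy)oct-7-enoate
Product: 21 methyl (2S,3R,6R)-3-[3,3-dimethyl-2-(trifluoromethylsulfonyloxy)cyclohex-1-en-1-yl]-2,3,6-trimethyl-6-(triethylsilyloxy)oct-7-enoate, via lithium enolate 20 (not isolated)
Conditions: LiBH(s-Bu)3, THF, −78 °C; then PhNTf2, −78 → 0 °C; AcOH quench
Reagents that add atoms: N-phenylbis(trifluoromethanesulfonimide), O=S(=O)(N(c1ccccc1)S(=O)(=O)C(F)(F)F)C(F)(F)F
Why: Conjugate (1,4) hydride reduction of the β-unsubstituted enone by the bulky trialkylborohydride gives the C5–C10 enolate regiospecifically (C4 is quaternary, so no other enolate exists), and O-sulfonylation fixes the tetrasubstituted C5=C10 alkene; the methyl ester is not reduced at −78 °C.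

Step 13
Reactants: 21 methyl (2S,3R,6R)-3-[3,3-dimethyl-2-(trifluoromethylsulfonyloxy)cyclohex-1-en-1-yl]-2,3,6-trimethyl-6-(triethylsilyloxy)oct-7-enoate
Product: 22 methyl (2S,3R,6R)-3-[2-(methoxycarbonyl)-3,3-dimethylcyclohex-1-en-1-yl]-2,3,6-trimethyl-6-(triethylsilyloxy)oct-7-enoate
Conditions: Pd(OAc)2 (10 mol%), 1,3-bis(diphenylphosphino)propane, CO (1 atm), MeOH, Et3N, DMF, 70 °C
Reagents that add atoms: carbon monoxide, [C-]#[O+]; methanol, CO
Why: Palladium-catalysed alkoxycarbonylation of a vinyl triflate; oxidative addition to zerovalent palladium, CO insertion and methanolysis place C6 on C5 without moving the alkene, and CO insertion should outrun any Heck-type reaction with the remote vinyl group.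

Step 14
Reactants: 22 methyl (2S,3R,6R)-3-[2-(methoxycarbonyl)-3,3-dimethylcyclohex-1-en-1-yl]-2,3,6-trimethyl-6-(triethylsilyloxy)oct-7-enoate
Product: 23 (2S,3R,6R)-3-[2-(hydroxymethyl)-3,3-dimethylcyclohex-1-en-1-yl]-2,3,6-trimethyl-6-(triethylsilyloxy)oct-7-en-1-ol
Conditions: i-Bu2AlH (excess), CH2Cl2, −78 → 0 °C; aq. potassium sodium tartrate
Reagents that add atoms: none
Why: Hydride reduction of both esters by the aluminium hydride gives the allylic C6 alcohol and the primary C7 alcohol; no stereocentre is affected.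

Step 15
Reactants: 23 (2S,3R,6R)-3-[2-(hydroxymethyl)-3,3-dimethylcyclohex-1-en-1-yl]-2,3,6-trimethyl-6-(triethylsilyloxy)oct-7-en-1-ol
Product: 24 (2S,3R,6R)-3-(2-formyl-3,3-dimethylcyclohex-1-en-1-yl)-2,3,6-trimethyl-6-(triethylsilyloxy)oct-7-enal (seco ring B dialdehyde)
Conditions: Dess–Martin periodinane, NaHCO3, CH2Cl2, 0 → 23 °C; used at once
Reagents that add atoms: none
Why: Dess–Martin oxidation of both primary alcohols; the buffered, non-basic medium should keep the α-stereocentre C8 and the alkene position.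

Step 16
Reactants: 24 (2S,3R,6R)-3-(2-formyl-3,3-dimethylcyclohex-1-en-1-yl)-2,3,6-trimethyl-6-(triethylsilyloxy)oct-7-enal
Product: 25 (6S,7R,8S,9R,13R)-13-(triethylsilyloxy)halima-5(10),14-diene-6,7-diol
Conditions: SmI2 (2.5 equiv, 0.1 M in THF), t-BuOH (2.2 equiv), THF (high dilution), −78 → 0 °C
Reagents that add atoms: none
Why: Divalent samarium transfers one electron to the conjugated C6 aldehyde and one to the C7 aldehyde (or the first ketyl adds to the second, samarium-bound carbonyl and the resulting oxygen radical is reduced) and the two carbonyl carbons join; the closest known reaction type is the SmI2-promoted intramolecular pinacol coupling of 1,6-dialdehydes to cis-cyclohexane-1,2-diols. Ring B closes by a 6-exo-trig ketyl addition to the C6 carbonyl carbon in a chair-like array, the quaternary C9 and the cis-fixed C5=C10 alkene holding the two termini close. C6 and C7 should come out cis because both oxygens stay bound to one trivalent samarium centre in the cyclic transition state; the face is set by C8, whose methyl sits pseudo-equatorial so that both new C–O bonds form anti to it, with the C6 oxygen pseudo-axial to escape allylic strain with the C4 methyls. The step needs C6–C7 coupling to win over conjugate reduction or β-coupling of the enal and over intermolecular coupling: C10 is fully substituted and shielded by C9, closure from C10 would give a four-membered ring, and high dilution with t-BuOH as proton source favours the intramolecular diolate. The vinyl group and the tertiary silyl ether are inert to SmI2.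

Step 17
Reactants: 25 (6S,7R,8S,9R,13R)-13-(triethylsilyloxy)halima-5(10),14-diene-6,7-diol
Product: 26 (6S,7R,8S,9R,13R)-halima-5(10),14-diene-6,7,13-triol
Conditions: Bu4NF, AcOH (1:1), THF, 0 → 23 °C
Reagents that add atoms: none
Why: Fluoride-induced desilylation of the tertiary silyl ether, buffered with acetic acid; doing this before acetylation means no acetate is ever exposed to fluoride, so acyl migration between O7 and O6 cannot occur.

Step 18
Reactants: 26 (6S,7R,8S,9R,13R)-halima-5(10),14-diene-6,7,13-triol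
Product: 27 (6S,7R,8S,9R,13R)-7-acetoxyhalima-5(10),14-diene-6,13-diol (CNP0126002.3)
Conditions: Ac2O (1.1 equiv), pyridine, DMAP (0.05 equiv), CH2Cl2, −20 → 0 °C
Reagents that add atoms: acetic anhydride, CC(=O)OC(C)=O
Why: Selective acylation; the equatorial C7 hydroxyl should react first, since the allylic C6 hydroxyl is pseudo-axial and shielded by the C4 methyls across C5 and the tertiary C13 hydroxyl does not acylate under these conditions.

**Compound list**

1 | (R)-(−)-linalool, (3R)-3,7-dimethylocta-1,6-dien-3-ol | C=C[C@](C)(O)CCC=C(C)C | starting material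
2 | (3R)-3,7-dimethyl-3-(triethylsilyloxy)octa-1,6-diene | C=C[C@](C)(O[Si](CC)(CC)CC)CCC=C(C)C | intermediate
3 | (4R)-4-methyl-4-(triethylsilyloxy)hex-5-enal | C=C[C@](C)(O[Si](CC)(CC)CC)CCC=O | intermediate
4 | 2,2-dimethylcyclohexanone | CC1(C)CCCCC1=O | starting material
5 | lithium 6,6-dimethylcyclohex-1-en-1-olate (lithium enolate of 4, formed in the flask) | [Li+].[O-]C1=CCCCC1(C)C | intermediate
6 | 6-[(4R)-1-hydroxy-4-methyl-4-(triethylsilyloxy)hex-5-en-1-yl]-2,2-dimethylcyclohexan-1-one (mixture at the two new centres) | C=C[C@](C)(O[Si](CC)(CC)CC)CCC(O)C1CCCC(C)(C)C1=O | intermediate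
7 | 2,2-dimethyl-6-[(4R)-4-methyl-4-(triethylsilyloxy)hex-5-enoyl]cyclohexan-1-one (keto form) | C=C[C@](C)(O[Si](CC)(CC)CC)CCC(=O)C1CCCC(C)(C)C1=O | intermediate
8 | (1E,4R)-1-(3,3-dimethyl-2-oxocyclohexylidene)-4-methyl-4-(triethylsilyloxy)hex-5-en-1-yl trifluoromethanesulfonate | C=C[C@](C)(O[Si](CC)(CC)CC)CC/C(OS(=O)(=O)C(F)(F)F)=C1/CCCC(C)(C)C1=O | intermediate
9 | (6Z)-2,2-dimethyl-6-[(5R)-5-methyl-5-(triethylsilyloxy)hept-6-en-2-ylidene]cyclohexan-1-one | C=C[C@](C)(O[Si](CC)(CC)CC)CC/C(C)=C1/CCCC(C)(C)C1=O | intermediate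
10 | (1S,6Z)-2,2-dimethyl-6-[(5R)-5-methyl-5-(triethylsilyloxy)hept-6-en-2-ylidene]cyclohexan-1-ol | C=C[C@](C)(O[Si](CC)(CC)CC)CC/C(C)=C1/CCCC(C)(C)[C@@H]1O | intermediate
11 | propanoyl chloride | CCC(Cl)=O | starting material
12 | (1S,6Z)-2,2-dimethyl-6-[(5R)-5-methyl-5-(triethylsilyloxy)hept-6-en-2-ylidene]cyclohexyl propanoate | C=C[C@](C)(O[Si](CC)(CC)CC)CC/C(C)=C1/CCCC(C)(C)[C@@H]1OC(=O)CC | intermediate
13 | lithium enolate of 12, C17 methyl syn to O–Li (formed in the flask) | C=C[C@](C)(O[Si](CC)(CC)CC)CC/C(C)=C1/CCCC(C)(C)[C@@H]1O/C([O-])=C/C.[Li+] | intermediate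
14 | (Z)-O-(tert-butyldimethylsilyl) ketene acetal of 12 (formed in the flask) | C=C[C@](C)(O[Si](CC)(CC)CC)CC/C(C)=C1/CCCC(C)(C)[C@@H]1O/C(O[Si](C)(C)C(C)(C)C)=C/C | intermediate
15 | tert-butyldimethylsilyl (2S,3R,6R)-3-(3,3-dimethylcyclohex-1-en-1-yl)-2,3,6-trimethyl-6-(triethylsilyloxy)oct-7-enoate (formed in the flask) | C=C[C@](C)(O[Si](CC)(CC)CC)CC[C@@](C)(C1=CC(C)(C)CCC1)[C@H](C)C(=O)O[Si](C)(C)C(C)(C)C | intermediate
16 | (2S,3R,6R)-3-(3,3-dimethylcyclohex-1-en-1-yl)-2,3,6-trimethyl-6-(triethylsilyloxy)oct-7-enoic acid | C=C[C@](C)(O[Si](CC)(CC)CC)CC[C@@](C)(C1=CC(C)(C)CCC1)[C@H](C)C(=O)O | intermediate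
17 | methyl (2S,3R,6R)-3-(3,3-dimethylcyclohex-1-en-1-yl)-2,3,6-trimethyl-6-(triethylsilyloxy)oct-7-enoate | C=C[C@](C)(O[Si](CC)(CC)CC)CC[C@@](C)(C1=CC(C)(C)CCC1)[C@H](C)C(=O)OC | intermediate
18 | methyl (2S,3R,6R)-3-(6-hydroperoxy-5,5-dimethylcyclohex-1-en-1-yl)-2,3,6-trimethyl-6-(triethylsilyloxy)oct-7-enoate (C5 epimers, formed in the flask) | C=C[C@](C)(O[Si](CC)(CC)CC)CC[C@@](C)(C1=CCCC(C)(C)C1OO)[C@H](C)C(=O)OC | intermediate
19 | methyl (2S,3R,6R)-3-(5,5-dimethyl-6-oxocyclohex-1-en-1-yl)-2,3,6-trimethyl-6-(triethylsilyloxy)oct-7-enoate | C=C[C@](C)(O[Si](CC)(CC)CC)CC[C@@](C)(C1=CCCC(C)(C)C1=O)[C@H](C)C(=O)OC | intermediate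
20 | lithium C5–C10 enolate of the saturated ketone from 19 (formed in the flask) | C=C[C@](C)(O[Si](CC)(CC)CC)CC[C@@](C)(C1=C([O-])C(C)(C)CCC1)[C@H](C)C(=O)OC.[Li+] | intermediate
21 | methyl (2S,3R,6R)-3-[3,3-dimethyl-2-(trifluoromethylsulfonyloxy)cyclohex-1-en-1-yl]-2,3,6-trimethyl-6-(triethylsilyloxy)oct-7-enoate | C=C[C@](C)(O[Si](CC)(CC)CC)CC[C@@](C)(C1=C(OS(=O)(=O)C(F)(F)F)C(C)(C)CCC1)[C@H](C)C(=O)OC | intermediate
22 | methyl (2S,3R,6R)-3-[2-(methoxycarbonyl)-3,3-dimethylcyclohex-1-en-1-yl]-2,3,6-trimethyl-6-(triethylsilyloxy)oct-7-enoate | C=C[C@](C)(O[Si](CC)(CC)CC)CC[C@@](C)(C1=C(C(=O)OC)C(C)(C)CCC1)[C@H](C)C(=O)OC | intermediate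
23 | (2S,3R,6R)-3-[2-(hydroxymethyl)-3,3-dimethylcyclohex-1-en-1-yl]-2,3,6-trimethyl-6-(triethylsilyloxy)oct-7-en-1-ol | C=C[C@](C)(O[Si](CC)(CC)CC)CC[C@@](C)(C1=C(CO)C(C)(C)CCC1)[C@H](C)CO | intermediate
24 | (2S,3R,6R)-3-(2-formyl-3,3-dimethylcyclohex-1-en-1-yl)-2,3,6-trimethyl-6-(triethylsilyloxy)oct-7-enal (seco ring B dialdehyde) | C=C[C@](C)(O[Si](CC)(CC)CC)CC[C@@](C)(C1=C(C=O)C(C)(C)CCC1)[C@H](C)C=O | intermediate
25 | (6S,7R,8S,9R,13R)-13-(triethylsilyloxy)halima-5(10),14-diene-6,7-diol | C=C[C@](C)(O[Si](CC)(CC)CC)CC[C@@]1(C)C2=C([C@H](O)[C@H](O)[C@H]1C)C(C)(C)CCC2 | intermediate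
26 | (6S,7R,8S,9R,13R)-halima-5(10),14-diene-6,7,13-triol | C=C[C@](C)(O)CC[C@@]1(C)C2=C([C@H](O)[C@H](O)[C@H]1C)C(C)(C)CCC2 | intermediate
27 | (6S,7R,8S,9R,13R)-7-acetoxyhalima-5(10),14-diene-6,13-diol (CNP0126002.3) | C=C[C@](C)(O)CC[C@@]1(C)C2=C([C@H](O)[C@H](OC(C)=O)[C@H]1C)C(C)(C)CCC2 | target

**Step count and risks**

Total step count: 18. Longest linear sequence: 18 steps, from 1 to 27 (4 and 11 enter as bought materials).

The three steps most likely to fail:

Step 16 (key step). What may go wrong: over-reduction (conjugate reduction of the enal, or reduction of either aldehyde to the alcohol) competing with coupling, or leakage to the trans diol or to the face syn to the C8 methyl. Fallback, same C6–C7 disconnection by another mechanism: setting out from 24, McMurry reductive coupling with TiCl3(DME)1.5 and Zn–Cu in refluxing DME should join C6 and C7 as an alkene and give 13-(triethylsilyloxy)halima-5(10),6,14-triene F8. Syn-dihydroxylation of its disubstituted, diene-activated C6=C7 bond with catalytic OsO4 and N-methylmorpholine N-oxide, from the face anti to the C8 methyl and stopped before the hindered vinyl group reacts, comes back to the route at 25.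

Step 5. What may go wrong: loss of regio- or stereocontrol in the O-sulfonylation (triflation of the ring oxygen, or reaction through the chelated enolate to the Z-triflate), which would carry the wrong C9=C10 geometry into the Claisen step and invert C8 relative to C9. Fallback: setting out from 3, MeMgBr addition should give (5R)-5-methyl-5-(triethylsilyloxy)hept-6-en-2-ol F1, and Dess–Martin oxidation the methyl ketone (5R)-5-methyl-5-(triethylsilyloxy)hept-6-en-2-one F2. Aldol addition of lithium enolate 5 to F2 in the presence of CeCl3 should give the tertiary aldol 6-[(5R)-2-hydroxy-5-methyl-5-(triethylsilyloxy)hept-6-en-2-yl]-2,2-dimethylcyclohexan-1-one F3. Dehydration of F3 with Burgess reagent should give 9 together with its (6E)-isomer F4; the two are separated on AgNO3-impregnated silica, F4 is re-equilibrated with catalytic iodine under light and recycled, and the route is rejoined at 9.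

Step 7. What may go wrong: poor facial discrimination by the oxazaborolidine because both carbonyl substituents are fully substituted, so that C5 is set with low selectivity and the error is passed on to C8 and C9. Fallback, resolution in place of asymmetric reduction: setting out from 9, Luche reduction (NaBH4, CeCl3·7H2O, MeOH) should give 10 together with its (1R)-epimer F5. Esterification of the mixture with (S)-O-methylmandelic acid (carbodiimide, DMAP) should give the (S)-O-methylmandelate of 10 F6 and the (S)-O-methylmandelate of the (1R)-alcohol F7, separated by chromatography. LiAlH4 cleaves F6 and comes back to the route at 10; F5 recovered from F7 is re-oxidised to 9 and recycled.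

Further compounds
F1 | step 5 | (5R)-5-methyl-5-(triethylsilyloxy)hept-6-en-2-ol (C2 epimers) | C=C[C@](C)(O[Si](CC)(CC)CC)CCC(C)O
F2 | step 5 | (5R)-5-methyl-5-(triethylsilyloxy)hept-6-en-2-one | C=C[C@](C)(O[Si](CC)(CC)CC)CCC(C)=O
F3 | step 5 | 6-[(5R)-2-hydroxy-5-methyl-5-(triethylsilyloxy)hept-6-en-2-yl]-2,2-dimethylcyclohexan-1-one (mixture at the two new centres) | C=C[C@](C)(O[Si](CC)(CC)CC)CCC(C)(O)C1CCCC(C)(C)C1=O
F4 | step 5 | (6E)-2,2-dimethyl-6-[(5R)-5-methyl-5-(triethylsilyloxy)hept-6-en-2-ylidene]cyclohexan-1-one | C=C[C@](C)(O[Si](CC)(CC)CC)CC/C(C)=C1\CCCC(C)(C)C1=O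
F5 | step 7 | (1R,6Z)-2,2-dimethyl-6-[(5R)-5-methyl-5-(triethylsilyloxy)hept-6-en-2-ylidene]cyclohexan-1-ol | C=C[C@](C)(O[Si](CC)(CC)CC)CC/C(C)=C1/CCCC(C)(C)[C@H]1O
F6 | step 7 | (1S,6Z)-2,2-dimethyl-6-[(5R)-5-methyl-5-(triethylsilyloxy)hept-6-en-2-ylidene]cyclohexyl (S)-2-methoxy-2-phenylacetate | C=C[C@](C)(O[Si](CC)(CC)CC)CC/C(C)=C1/CCCC(C)(C)[C@@H]1OC(=O)[C@@H](OC)c1ccccc1
F7 | step 7 | (1R,6Z)-2,2-dimethyl-6-[(5R)-5-methyl-5-(triethylsilyloxy)hept-6-en-2-ylidene]cyclohexyl (S)-2-methoxy-2-phenylacetate | C=C[C@](C)(O[Si](CC)(CC)CC)CC/C(C)=C1/CCCC(C)(C)[C@H]1OC(=O)[C@@H](OC)c1ccccc1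
F8 | step 16 | 13-(triethylsilyloxy)halima-5(10),6,14-triene (C8, C9 and C13 as in 24) | C=C[C@](C)(O[Si](CC)(CC)CC)CC[C@@]1(C)C2=C(C=C[C@H]1C)C(C)(C)CCC2
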